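The time of reading is what I have to plan around: 0.667 min after the start the red run holds 27.0% of target, at 2.00 min it holds 35.6%, and at 80.0 min it is back at 20.8%.

| flask | substrate | free catalyst | remark | time |
|---|---|---|---|---|
| red | 0.10 M | 0.5 mol% | run made earlier |  |
| blue | 0.15 M | 0.5 mol% | run made earlier |  |
| ochre | 0.20 M | 1 mol% | run made earlier |  |
| flask | 0.20 M | 0.5 mol% |  | 1.5 h |

| run | time / min | target / % | substrate / % |
|---|---|---|---|
| red | 0.667 | 27.0 | 53.3 |
| red | 2.00 | 35.6 | 32.1 |
| red | 5.00 | 29.0 | 26.5 |
| red | 12.0 | 23.8 | 23.0 |
| red | 30.0 | 20.9 | 21.4 |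
| red | 80.0 | 20.8 | 22.8 |
| blue | 0.667 | 27.4 | 53.4 |
| blue | 2.00 | 32.4 | 33.9 |
| blue | 5.00 | 29.2 | 28.2 |
| blue | 12.0 | 23.2 | 19.9 |
| blue | 30.0 | 21.4 | 21.3 |
| blue | 80.0 | 22.1 | 20.7 |
| ochre | 0.667 | 26.1 | 55.3 |
| ochre | 2.50 | 34.1 | 30.3 |
| ochre | 8.00 | 28.9 | 23.3 |
| ochre | 25.0 | 21.5 | 21.3 |
| ochre | 80.0 | 21.5 | 21.3 |

(scatter of a reading: 1 percentage point)

- the moment within 1.5 h at which there is most target, in min
- the amount of target, in percent of the substrate charged, at that time
- earliest time at which at least nineteen twentieths of that best amount are there, in min
- latest time at which they still are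



At the first reading red and blue show 53.3% and 53.4% of substrate, and ochre, with twice the loading, shows 55.3%. The percent curves lie close together, so I carry them to the flask. I write F for the resting level of target, the mean of the last readings, 21.5%; substrate comes to rest near it too.

The first rung of the ladder is the fall of substrate. Its excess over F at the first reading of red and blue gives a time τf of 0.740 min. The second rung is the crest C, the mean of the highest readings, 34.0%. The third rung is the fall of target. Its mean reading in red and blue goes from 29.1% at 5.00 min to 23.5% at 12.0 min, so its excess over F goes from 7.6 percentage points to 2 points, which gives a time τs of 5.29 min. That is slower than τf by a factor of 7.15, so target fills first and drains afterwards.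

I carry the lift L, the crest over the resting level of target: 1.59, the kinetic amount over the thermodynamic one (kinetic against thermodynamic control). For the flask I expect a best near C around 2.00 min. The mark at 95.0% of C is passed on the way up between 0.667 min and 2.00 min, and running τs back from 5.00 min gives the way down at 3.13 min.

The forecast puts the top at 2 min with 34.3%, from 1.2 min to 0.056 h, later than my closing time, on the ground that "The fractional curves of red and blue coincide".

The flask gives 34.1% at 1.84 min, and holds 95.0% of that from 1.15 min to 0.0517 h.

    substrate ⇌ target (K = 1.00, k = 0.0118 s⁻¹)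
    substrate ⇌ isomer of the product (K = 0.370, k = 0.00389 s⁻¹)
    substrate ⇌ dormant form (K = 2.40, k = 0.00380 s⁻¹)
    free catalyst → spent catalyst (k = 0.00283 s⁻¹)

Dormant form stands at 19.9% at the best time and at 50.3% after 1.50 h. Target ends the flask at 21.0%, so the lift of the flask is 1.62. In the neighbour flask, with 0.080 M of substrate, target ends at 21.0%, which L lifts to 33.2%, and its best stands at 34.1%.

(The earlier runs and the new flask come from a simulation on assumed constants; noise was put on by code.)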